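**Strategy.** Everything rests on disconnecting the skipped arene–olefin unit at the bond between the benzylic C1' methylene on ring A and the vinylic C2'H of the E-C2'=C3' olefin. In one operation a benzylic zinc reagent of the acetyl-protected toluhydroquinone is coupled under palladium catalysis, with retention of geometry, to an E-alkenyl iodide that already carries both ketones, the cis-1,2-dimethylcyclopentane (ring B) and the epoxide. The iodoalkene serves twice: syn-methylalumination of a terminal alkyne fixes the E geometry, and its electron-poor character lets the prenyl olefin be epoxidised selectively. Ring B arises from a meso bicyclo[3.3.0]octanone by enantioselective enolisation and ozonolysis.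

Key step: step 13

Remarks and assumptions:
- Locants: ring A is the hydroquinone ring; the side chain runs from C1' (benzylic CH2) to C15' (epoxide CMe2); ring B is the cyclopentane C7'–C11' (C7' and C11' quaternary).
- Dione 1 is treated as a catalogue compound (it is the Weiss–Cook product of butane-2,3-dione and dimethyl 3-oxoglutarate).
- The sense of the enantiotopic deprotonation in step 3 would be checked by a trial; the enantiomer of the amide that gives the configuration drawn is used.
- Compounds 12, 13, 14, 17, 18, 19 and 20 are carried as mixtures of epimers at the carbinol or lactol carbons C5' and C12', which are not stereocentres of the target; their SMILES leave these centres open.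

**Step 1**
Reactants: 1 cis-1,5-dimethylbicyclo[3.3.0]octane-3,7-dione (meso, both angular methyls on one face); 2 2,2-dimethylpropane-1,3-diol
Product: 3 mono(2,2-dimethylpropane-1,3-diyl) ketal of 1
Conditions: 2 (1.0 equiv), p-TsOH·H2O (cat.), benzene, reflux, Dean–Stark
Reagents that add atoms: none
Why: Acid-catalysed ketalisation with one equivalent of diol should give the mono-ketal statistically (bis-ketal and 1 are recycled), and the cis relation of the angular methyl groups, which becomes the cis relation of C7' and C11', is already present in 1.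

**Step 2**
Reactants: 3 mono-ketal
Product: 6 cis-1,5-dimethylbicyclo[3.3.0]octan-3-one (meso), via ketal hydrazone 4 (not isolated), via deoxygenated ketal 5 (not isolated)
Conditions: N2H4·H2O, KOH, diethylene glycol, 130 °C then 200 °C; pentane extraction, then 2 M aq. HCl, acetone, 50 °C
Reagents that add atoms: water, O
Why: Wolff–Kishner reduction (Huang-Minlon variant) removes the free carbonyl through hydrazone 4 while the base-stable ketal survives, and acid hydrolysis of the crude ketal then unveils the remaining ketone of the meso bicycle whose unfunctionalised five-membered ring becomes ring B.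

**Step 3**
Reactants: 6 meso ketone
Product: 8 (1S,5R)-1,5-dimethyl-3-(trimethylsilyloxy)bicyclo[3.3.0]oct-2-ene, via lithium enolate 7 (not isolated)
Conditions: C2-symmetric bis(1-phenylethyl)amine (whichever enantiomer delivers (1S,5R)-8), n-BuLi, THF, −78 to 0 °C; then TMSCl (5 equiv) and 6, −100 °C; Et3N quench
Reagents that add atoms: chlorotrimethylsilane, C[Si](C)(C)Cl
Why: Enantioselective deprotonation of a meso ketone by a C2-symmetric chiral lithium amide with in situ silyl trapping (asymmetric desymmetrisation) should distinguish the enantiotopic C2 and C4 methylenes, placing the enol double bond next to the ring-fusion carbon destined to be C11' and thereby fixing the absolute configuration of both quaternary centres (C7' R, C11' R) at once.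

**Step 4**
Reactants: 8 silyl enol ether
Product: 10 2-[(1R,2R)-2-formyl-1,2-dimethylcyclopentyl]acetic acid, via methoxy hydroperoxide 9 (not isolated)
Conditions: O3, CH2Cl2/MeOH, −78 °C; Me2S, −78 °C to rt; aqueous work-up at pH 3
Reagents that add atoms: ozone, [O-][O+]=O
Why: Ozonolysis of the silyl enol ether cleaves the C2=C3 bond to a formyl group on C11' and, after reduction of the methoxy hydroperoxide by Me2S and hydrolysis of the silyl ester, a carboxymethyl group on C7', without touching the quaternary centres.

**Step 5**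
Reactants: 10 aldehyde acid; 11 4,4,5,5-tetramethyl-2-(2-methylbut-3-en-2-yl)-1,3,2-dioxaborolane
Product: 13 (4aR,7aR)-4a,7a-dimethyl-1-(3-methylbut-2-en-1-yl)hexahydrocyclopenta[c]pyran-3(1H)-one (C1 epimers), via boryl ether 12 (not isolated)
Conditions: 11 (1.5 equiv), (PhO)2P(O)OH (10 mol %), toluene, rt to 45 °C; then PPTS (cat.), 50 °C
Reagents that add atoms: none
Why: Allylboration through a six-membered chair transition state proceeds with allylic transposition, so the tertiary boronate should deliver the linear 3-methylbut-2-enyl group to the aldehyde carbon (C12') and the boryl ether then lactonises onto the cis carboxymethyl arm, the new carbinol centre C12' being formed without control because it is oxidised in step 10.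

**Step 6**
Reactants: 13 lactone
Product: 14 (4aR,7aR)-4a,7a-dimethyl-1-(3-methylbut-2-en-1-yl)octahydrocyclopenta[c]pyran-3-ol (lactol, epimers at C1 and C3)
Conditions: i-Bu2AlH (1.1 equiv), CH2Cl2, −78 °C; aq. KNaC4H4O6 (potassium sodium tartrate)
Reagents that add atoms: none
Why: Partial reduction of a lactone by i-Bu2AlH at −78 °C stops at the tetrahedral aluminium hemiacetal, which gives the lactol on work-up, the new anomeric centre being of no consequence.

**Step 7**
Reactants: 14 lactol; 15 3-bromoprop-1-yne
Product: 17 1-[(1R,2R)-2-(2-hydroxypent-4-yn-1-yl)-1,2-dimethylcyclopentyl]-4-methylpent-3-en-1-ol (carbinol epimers), via allenylzinc bromide 16 (not isolated)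
Conditions: 15 (2 equiv), Zn dust, THF/sat. aq. NH4Cl, 0 °C to rt
Reagents that add atoms: none
Why: Zinc-mediated Barbier propargylation of the open hydroxy-aldehyde form of the lactol proceeds through allenylzinc bromide by SE2' addition to give the homopropargylic alcohol, whose C5' carbinol centre is formed unselectively and is oxidised in step 10.

**Step 8**
Reactants: 17 alkyne diol
Product: 19 (E)-1-[(1R,2R)-2-(1-hydroxy-4-methylpent-3-en-1-yl)-1,2-dimethylcyclopentyl]-5-iodo-4-methylpent-4-en-2-ol (carbinol epimers), via alkenylalane 18 (not isolated)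
Conditions: AlMe3 (6 equiv), Cp2ZrCl2 (1 equiv), CH2Cl2, 0 °C to rt; then I2 (1.2 equiv), THF, −30 °C; aq. Na2S2O3 and potassium sodium tartrate work-up
Reagents that add atoms: trimethylaluminium, C[Al](C)C; iodine, II
Why: Zirconium-catalysed methylalumination of the terminal alkyne is a syn addition that places methyl on C3' and aluminium on C2', and iodinolysis of the C–Al bond with retention should give the E-iodoalkene that fixes the geometry of the C2'=C3' olefin, the trisubstituted olefin being inert and the hydroxyls being carried as aluminium alkoxides.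

**Step 9**
Reactants: 19 iodoalkene diol
Product: 20 (E)-1-[(1R,2R)-2-{2-[(2S)-3,3-dimethyloxiran-2-yl]-1-hydroxyethyl}-1,2-dimethylcyclopentyl]-5-iodo-4-methylpent-4-en-2-ol (carbinol epimers)
Conditions: L-fructose-derived Shi ketone (0.4 equiv), Oxone (2KHSO5·KHSO4·K2SO4), K2CO3, Bu4NHSO4, MeCN/CH2(OMe)2, aq. Na2B4O7/Na2EDTA buffer (pH 10.5), 0 °C
Reagents that add atoms: potassium peroxymonosulfate, [K+].[O-]S(=O)(=O)OO
Why: Shi asymmetric epoxidation by the chiral dioxirane should attack only the electron-rich C14'=C15' olefin (the iodoalkene is deactivated), and the L-fructose-derived ketone, mirror image of the catalyst that gives R epoxides from 2-methylalk-2-enes, sets C14' as S by reagent control in every carbinol epimer.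

**Step 10**
Reactants: 20 epoxy diol
Product: 21 (E)-1-[(1R,2R)-2-{2-[(2S)-3,3-dimethyloxiran-2-yl]acetyl}-1,2-dimethylcyclopentyl]-5-iodo-4-methylpent-4-en-2-one
Conditions: Dess–Martin periodinane (3 equiv), NaHCO3, CH2Cl2, 0 °C to rt
Reagents that add atoms: none
Why: Dess–Martin oxidation under bicarbonate buffer converts both secondary alcohols into ketones under neutral conditions that should leave the β,γ-unsaturated iodoalkenyl ketone unconjugated and the β,γ-epoxy ketone unopened, and it erases the two uncontrolled carbinol centres.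

**Step 11**
Reactants: 22 2,6-dimethylbenzene-1,4-diol
Product: 23 2,6-dimethylbenzene-1,4-diyl diacetate
Conditions: Ac2O, pyridine, DMAP (cat.), CH2Cl2, rt
Reagents that add atoms: acetic anhydride, CC(=O)OC(C)=O
Why: DMAP-catalysed acylation of both phenols protects the hydroquinone against oxidation and makes the ring electron-poor enough for the radical bromination that follows.

**Step 12**
Reactants: 23 diacetate
Product: 24 2-(bromomethyl)-6-methylbenzene-1,4-diyl diacetate
Conditions: NBS (1.0 equiv), AIBN (cat.), PhCF3, 80 °C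
Reagents that add atoms: N-bromosuccinimide, O=C1CCC(=O)N1Br
Why: Wohl–Ziegler benzylic bromination with one equivalent of NBS should brominate one of the two equivalent methyl groups (dibromide and unreacted 23 are separated), the acetoxy groups suppressing ring bromination.

**Step 13**
Reactants: 24 benzylic bromide; 21 alkenyl iodide
Product: 26 2-{(2E)-6-[(1R,2R)-2-{2-[(2S)-3,3-dimethyloxiran-2-yl]acetyl}-1,2-dimethylcyclopentyl]-3-methyl-5-oxohex-2-en-1-yl}-6-methylbenzene-1,4-diyl diacetate, via benzylic zinc bromide 25 (not isolated)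
Conditions: 24 (1.5 equiv), Zn dust, LiCl, THF, 0 °C; then 21, Pd(PPh3)4 (5 mol %), THF, rt
Reagents that add atoms: none
Why: Zinc inserts into the benzylic C–Br bond of 24 to give 25; zerovalent palladium adds oxidatively to the C2'–I bond of 21 with retention, the benzyl group passes from zinc to divalent palladium, and reductive elimination forms the C1'–C2' bond and returns the catalyst. The closest known reaction type is the Negishi cross-coupling of benzylic zinc halides with alkenyl iodides to give allylarenes. No ring is closed and no stereocentre is created; the E geometry installed in step 8 is carried over because neither oxidative addition nor reductive elimination changes the double-bond configuration. The step needs chemoselectivity for the alkenyl iodide over two ketones, the epoxide and the aryl acetates, which rests on the low nucleophilicity and basicity of the benzylic zinc halide and on the absence of added base, so that the C4' methylene is not deprotonated (no conjugation of the C2'=C3' olefin) and the β,γ-epoxy ketone is not opened by elimination. Site selectivity is secured by the single C(sp2)–I bond, the only bond of 21 that adds to zerovalent palladium at room temperature.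

**Step 14**
Reactants: 26 coupled diacetate
Product: 27 (E)-6-(2,5-dihydroxy-3-methylphenyl)-1-[(1R,2R)-2-{2-[(2S)-3,3-dimethyloxiran-2-yl]acetyl}-1,2-dimethylcyclopentyl]-4-methylhex-4-en-2-one (target)
Conditions: NH4OAc, MeOH/H2O (4:1), degassed, rt
Reagents that add atoms: none
Why: Neutral ammonium-acetate-mediated solvolysis cleaves aryl acetates selectively under conditions in which the base-labile β,γ-epoxy ketone and β,γ-unsaturated ketone should persist, oxygen being excluded to keep the hydroquinone from oxidising.

**Compound list**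
1 | cis-1,5-dimethylbicyclo[3.3.0]octane-3,7-dione (meso) | C1[C@@]2(C)CC(=O)C[C@@]2(C)CC1=O | starting material
2 | 2,2-dimethylpropane-1,3-diol | OCC(C)(C)CO | starting material
3 | cis-7,7-(2,2-dimethylpropane-1,3-diyldioxy)-1,5-dimethylbicyclo[3.3.0]octan-3-one | C1[C@@]2(C)CC3(OCC(C)(C)CO3)C[C@@]2(C)CC1=O | intermediate
4 | hydrazone of 3 | C1[C@@]2(C)CC3(OCC(C)(C)CO3)C[C@@]2(C)CC1=NN | intermediate
5 | cis-3,3-(2,2-dimethylpropane-1,3-diyldioxy)-1,5-dimethylbicyclo[3.3.0]octane | C1[C@@]2(C)CC3(OCC(C)(C)CO3)C[C@@]2(C)CC1 | intermediate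
6 | (1R,5S)-1,5-dimethylbicyclo[3.3.0]octan-3-one (meso, cis) | C1[C@@]2(C)CCC[C@@]2(C)CC1=O | intermediate
7 | lithium (1S,5R)-1,5-dimethylbicyclo[3.3.0]oct-2-en-3-olate | C1[C@@]2(C)CCC[C@@]2(C)C=C1O[Li] | intermediate
8 | (1S,5R)-1,5-dimethyl-3-(trimethylsilyloxy)bicyclo[3.3.0]oct-2-ene | C1[C@@]2(C)CCC[C@@]2(C)C=C1O[Si](C)(C)C | intermediate
9 | trimethylsilyl 2-{(1R,2R)-2-[hydroperoxy(methoxy)methyl]-1,2-dimethylcyclopentyl}acetate | C[Si](C)(C)OC(=O)C[C@@]1(C)CCC[C@@]1(C)C(OC)OO | intermediate
10 | 2-[(1R,2R)-2-formyl-1,2-dimethylcyclopentyl]acetic acid | OC(=O)C[C@@]1(C)CCC[C@@]1(C)C=O | intermediate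
11 | 4,4,5,5-tetramethyl-2-(2-methylbut-3-en-2-yl)-1,3,2-dioxaborolane | C=CC(C)(C)B1OC(C)(C)C(C)(C)O1 | starting material
12 | 2-[(1R,2R)-1,2-dimethyl-2-{4-methyl-1-[(4,4,5,5-tetramethyl-1,3,2-dioxaborolan-2-yl)oxy]pent-3-en-1-yl}cyclopentyl]acetic acid (epimers) | OC(=O)C[C@@]1(C)CCC[C@@]1(C)C(CC=C(C)C)OB1OC(C)(C)C(C)(C)O1 | intermediate
13 | (4aR,7aR)-4a,7a-dimethyl-1-(3-methylbut-2-en-1-yl)hexahydrocyclopenta[c]pyran-3(1H)-one (C1 epimers) | O=C1C[C@@]2(C)CCC[C@@]2(C)C(CC=C(C)C)O1 | intermediate
14 | (4aR,7aR)-4a,7a-dimethyl-1-(3-methylbut-2-en-1-yl)octahydrocyclopenta[c]pyran-3-ol (epimers) | OC1C[C@@]2(C)CCC[C@@]2(C)C(CC=C(C)C)O1 | intermediate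
15 | 3-bromoprop-1-yne | C#CCBr | starting material
16 | propa-1,2-dien-1-ylzinc bromide | C=C=C[Zn]Br | intermediate
17 | 1-[(1R,2R)-2-(2-hydroxypent-4-yn-1-yl)-1,2-dimethylcyclopentyl]-4-methylpent-3-en-1-ol (epimers) | C#CCC(O)C[C@@]1(C)CCC[C@@]1(C)C(O)CC=C(C)C | intermediate
18 | (E)-alkenyl(dimethyl)alane of 17 as its bis(dimethylaluminium) alkoxide | C/C(=C\[Al](C)C)CC(O[Al](C)C)C[C@@]1(C)CCC[C@@]1(C)C(O[Al](C)C)CC=C(C)C | intermediate
19 | (E)-1-[(1R,2R)-2-(1-hydroxy-4-methylpent-3-en-1-yl)-1,2-dimethylcyclopentyl]-5-iodo-4-methylpent-4-en-2-ol (epimers) | C/C(=C\I)CC(O)C[C@@]1(C)CCC[C@@]1(C)C(O)CC=C(C)C | intermediate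
20 | (E)-1-[(1R,2R)-2-{2-[(2S)-3,3-dimethyloxiran-2-yl]-1-hydroxyethyl}-1,2-dimethylcyclopentyl]-5-iodo-4-methylpent-4-en-2-ol (epimers) | C/C(=C\I)CC(O)C[C@@]1(C)CCC[C@@]1(C)C(O)C[C@@H]1OC1(C)C | intermediate
21 | (E)-1-[(1R,2R)-2-{2-[(2S)-3,3-dimethyloxiran-2-yl]acetyl}-1,2-dimethylcyclopentyl]-5-iodo-4-methylpent-4-en-2-one | C/C(=C\I)CC(=O)C[C@@]1(C)CCC[C@@]1(C)C(=O)C[C@@H]1OC1(C)C | intermediate
22 | 2,6-dimethylbenzene-1,4-diol | Cc1cc(O)cc(C)c1O | starting material
23 | 2,6-dimethylbenzene-1,4-diyl diacetate | Cc1cc(OC(C)=O)cc(C)c1OC(C)=O | intermediate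
24 | 2-(bromomethyl)-6-methylbenzene-1,4-diyl diacetate | BrCc1cc(OC(C)=O)cc(C)c1OC(C)=O | intermediate
25 | [2,5-bis(acetyloxy)-3-methylbenzyl]zinc bromide | Br[Zn]Cc1cc(OC(C)=O)cc(C)c1OC(C)=O | intermediate
26 | 2-{(2E)-6-[(1R,2R)-2-{2-[(2S)-3,3-dimethyloxiran-2-yl]acetyl}-1,2-dimethylcyclopentyl]-3-methyl-5-oxohex-2-en-1-yl}-6-methylbenzene-1,4-diyl diacetate | C/C(=C\Cc1cc(OC(C)=O)cc(C)c1OC(C)=O)CC(=O)C[C@@]1(C)CCC[C@@]1(C)C(=O)C[C@@H]1OC1(C)C | intermediate
27 | (E)-6-(2,5-dihydroxy-3-methylphenyl)-1-[(1R,2R)-2-{2-[(2S)-3,3-dimethyloxiran-2-yl]acetyl}-1,2-dimethylcyclopentyl]-4-methylhex-4-en-2-one | C/C(=C\Cc1cc(O)cc(C)c1O)CC(=O)C[C@@]1(C)CCC[C@@]1(C)C(=O)C[C@@H]1OC1(C)C | target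

**Total step count:** 14. **Longest linear sequence:** 12 steps (steps 1–10, 13 and 14, from 1).

**Steps most likely to fail**

Step 13. The zinc halides formed may open or rearrange the β,γ-epoxy ketone by Lewis-acid activation, the benzylic zinc reagent may add to a ketone, or the benzylic partner may homocouple during zinc insertion. The fallback reverses the roles under salt-free, neutral conditions. Setting out from 21, iodine–tin exchange with Me3SnSnMe3 and PdCl2(MeCN)2 in NMP at rt would give the (E)-alkenyl(trimethyl)stannane F1. Stille coupling of F1 with bromide 24 (Pd2(dba)3, AsPh3, THF, 50 °C) would then come back to the route at 26.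

Step 9. The C12' hydroxyl may open the new epoxide intramolecularly at its tertiary carbon (tetrahydrofuranol formation) during the reaction or on silica, and conversion may stall on the epimeric diol mixture. The fallback changes the order of events so that no hydroxyl is present. Setting out from 19, Dess–Martin oxidation (NaHCO3, CH2Cl2) would give the iododienyl diketone F2. Shi epoxidation of F2 with the same L-fructose-derived ketone, at pH held near 9–10, would come back to the route at 21, bypassing 20.

Step 3. Discrimination between the enantiotopic α-methylenes may be insufficient because the angular methyl groups crowd both exo protons, which would erode the enantiomeric purity of every later compound. The fallback replaces asymmetric enolisation by classical resolution. Setting out from 6, enolisation with LiN(i-Pr)2 and TMSCl would give the racemic silyl enol ether F3, and ozonolysis as in step 4 the racemic aldehyde acid F4. Crystallisation of its salt with N,N-dimethyl-1-phenylethylamine (whichever enantiomer gives the less soluble salt of the (1R,2R)-acid) would give the diastereomerically pure salt F5. Acidification of F5 would come back to the route at 10.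

**Further compounds**
F1 | step 13 | (E)-1-[(1R,2R)-2-{2-[(2S)-3,3-dimethyloxiran-2-yl]acetyl}-1,2-dimethylcyclopentyl]-4-methyl-5-(trimethylstannyl)pent-4-en-2-one | C/C(=C\[Sn](C)(C)C)CC(=O)C[C@@]1(C)CCC[C@@]1(C)C(=O)C[C@@H]1OC1(C)C
F2 | step 9 | (E)-1-[(1R,2R)-1,2-dimethyl-2-(4-methylpent-3-enoyl)cyclopentyl]-5-iodo-4-methylpent-4-en-2-one | C/C(=C\I)CC(=O)C[C@@]1(C)CCC[C@@]1(C)C(=O)CC=C(C)C
F3 | step 3 | racemic cis-1,5-dimethyl-3-(trimethylsilyloxy)bicyclo[3.3.0]oct-2-ene (both enantiomers) | C1[C@@]2(C)CCC[C@@]2(C)C=C1O[Si](C)(C)C.C1[C@]2(C)CCC[C@]2(C)C=C1O[Si](C)(C)C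
F4 | step 3 | racemic cis-2-(2-formyl-1,2-dimethylcyclopentyl)acetic acid (both enantiomers) | OC(=O)C[C@@]1(C)CCC[C@@]1(C)C=O.OC(=O)C[C@]1(C)CCC[C@]1(C)C=O
F5 | step 3 | N,N-dimethyl-1-phenylethylammonium 2-[(1R,2R)-2-formyl-1,2-dimethylcyclopentyl]acetate (the structure does not show the hand of the amine) | [O-]C(=O)C[C@@]1(C)CCC[C@@]1(C)C=O.CC([NH+](C)C)c1ccccc1
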